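**Retrosynthetic overview**

- The target is 8-[(2S)-lavandulyl]kaempferol (lavandulyl = 5-methyl-2-(prop-1-en-2-yl)hex-4-en-1-yl). The strategy rests on C2'': a CH between two CH2 groups, C1'' (on C8 of ring A) and C3'' (on alkene carbon C4''), whose third carbon substituent, the isopropenyl group, can be delivered from boron.
- Ring C is opened at O1–C2 and C2–C3 (cyclodehydration, then Baker–Venkataraman acyl shift). Ring B leaves as a 4-oxygenated benzoate, and C3/C4 as a silyloxyacetyl group on ring A.
- Isopropenyl at C2'' is traced back to a pinacol boronate (Zweifel olefination, retention).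
- Key disconnection: C1''–C2'' and C3''–C4'' by enantioselective palladium-catalysed conjunctive coupling of a symmetric 2,6-bis(MOM-oxy)-4-(TIPS-oxy)benzyl pinacol boronate, vinyllithium and 2-methylprop-1-enyl triflate.
- Ring order: rings A and B are bought (phloroglucinol, a 4-oxygenated benzoic acid). Ring C is the only ring made (step 15); the TIPS ether on the future O5 forces closure through the oxygen next to C8.

Key step: step 6

Assumption: the sense of induction of the MandyPhos-type diphosphine with an arylmethyl migrating group is taken to follow the aryl and alkyl cases. The (Rp,Rp) antipode is written for the (S)-boronate; if a first run (oxidation of a sample to the carbinol, MTPA esters) shows the opposite sense, the (Sp,Sp) antipode is used with nothing else changed.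

**Route**

Step 1
Reactants: 1 phloroglucinol
Product: 2 5-[(triisopropylsilyl)oxy]benzene-1,3-diol
Conditions: TIPSCl (1 equiv), imidazole, DMF, 0 °C → rt (1 in threefold excess)
Reagents that add atoms: triisopropylsilyl chloride, CC(C)[Si](Cl)(C(C)C)C(C)C
Why: O-silylation of a phenol under imidazole catalysis, in which the excess of the cheap, water-soluble triol should hold the reaction at the monosilyl ether and is washed out with water afterwards.

Step 2
Reactants: 2 5-[(triisopropylsilyl)oxy]benzene-1,3-diol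
Product: 3 [3,5-bis(methoxymethoxy)phenoxy]triisopropylsilane
Conditions: MOMCl, i-Pr2NEt, CH2Cl2, 0 °C → rt
Reagents that add atoms: chloromethyl methyl ether, COCCl
Why: Williamson-type O-alkylation of both phenols by the reactive α-chloro ether under amine base, conditions that leave the aryl silyl ether untouched.

Step 3
Reactants: 3 [3,5-bis(methoxymethoxy)phenoxy]triisopropylsilane; 4 2-(bromomethyl)-4,4,5,5-tetramethyl-1,3,2-dioxaborolane
Product: 7 2-[[2,6-bis(methoxymethoxy)-4-[(triisopropylsilyl)oxy]phenyl]methyl]-4,4,5,5-tetramethyl-1,3,2-dioxaborolane, via aryllithium 5 (not isolated), via bromomethyl borate complex 6 (not isolated)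
Conditions: n-BuLi, THF, 0 °C; then 4, −78 °C → rt; chromatography (removes LiBr)
Reagents that add atoms: none
Why: directed ortho-metalation takes place at the only carbon flanked by two OMOM groups (the carbons next to OTIPS are shielded and not activated), and the aryllithium adds to boron of 4 to give a borate whose aryl group shifts 1,2 with loss of bromide (Matteson homologation).

Step 4
Reactants: 8 isobutyraldehyde
Product: 9 2-methylprop-1-en-1-yl trifluoromethanesulfonate
Conditions: Tf2O, 2,6-di-tert-butyl-4-methylpyridine, CH2Cl2, 0 °C → rt; distillation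
Reagents that add atoms: trifluoromethanesulfonic anhydride, O=S(=O)(OS(=O)(=O)C(F)(F)F)C(F)(F)F
Why: O-triflylation of the aldehyde followed by loss of its single α-proton to the hindered, non-nucleophilic base (enol triflate formation from an enolisable aldehyde), and with two identical methyl groups only one alkene isomer can form.

Step 5
Reactants: 10 tetravinyltin, Sn(CH=CH2)4
Product: 11 vinyllithium
Conditions: n-BuLi, pentane, rt; solid filtered, washed, dissolved in THF, titrated
Reagents that add atoms: n-butyllithium, [Li]CCCC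
Why: tin–lithium exchange driven by precipitation of vinyllithium from pentane gives a halide-free reagent, which matters because halide ions suppress the coupling of step 6.

Step 6
Reactants: 7 2-[[2,6-bis(methoxymethoxy)-4-[(triisopropylsilyl)oxy]phenyl]methyl]-4,4,5,5-tetramethyl-1,3,2-dioxaborolane; 11 vinyllithium; 9 2-methylprop-1-en-1-yl trifluoromethanesulfonate
Product: 13 2-[(2S)-1-[2,6-bis(methoxymethoxy)-4-[(triisopropylsilyl)oxy]phenyl]-5-methylhex-4-en-2-yl]-4,4,5,5-tetramethyl-1,3,2-dioxaborolane, via vinyl borate complex 12 (not isolated)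
Conditions: 11 (1.0 equiv), THF, 0 °C → rt; then Pd(OAc)2 (2 mol %), (Rp,Rp)-MandyPhos [2,2'-bis[α-(dimethylamino)benzyl]-1,1'-bis(diphenylphosphino)ferrocene, C52H50FeN2P2] (2.4 mol %), 9 (1.2 equiv), degassed THF, 60 °C
Reagents that add atoms: none
Why: Oxidative addition of triflate 9 to zerovalent palladium (formed from Pd(OAc)2 and the diphosphine) gives a cationic alkenylpalladium complex that binds the vinyl group of borate 12; this activation triggers a 1,2-metallate shift in which the arylmethyl group moves from boron to the vinyl α-carbon anti to palladium (C1''–C2''), and reductive elimination of the resulting β-boryl alkyl(alkenyl)palladium forms C3''–C4''. The closest known reaction type is the enantioselective palladium-catalysed conjunctive cross-coupling of vinylboron ate complexes with aryl and alkenyl triflates, which is established for sp3-carbon migrating groups on pinacol boronates. No ring is closed. The single new stereocentre, C2'', is set by the chiral ferrocenyl diphosphine, which selects the enantioface of the vinyl group to which palladium binds; 7 is achiral, so there is no substrate bias to overcome. The step needs migration of the arylmethyl carbon in preference to a pinacol oxygen, and conjunctive coupling in preference to direct Suzuki-type transfer of the vinyl or arylmethyl group: the first is secured by the much higher migratory aptitude of carbon in four-coordinate pinacol borates, the second by the halide-free medium (vinyllithium from tin–lithium exchange, a triflate electrophile, 7 freed of LiBr), which keeps palladium cationic, and by the chelating ligand, which speeds reductive elimination over β-hydride loss. The symmetric 2,6-bis(methoxymethoxy) pattern of 7 means that no regiochemical question arises on ring A at this stage.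

Step 7
Reactants: 13 2-[(2S)-1-[2,6-bis(methoxymethoxy)-4-[(triisopropylsilyl)oxy]phenyl]-5-methylhex-4-en-2-yl]-4,4,5,5-tetramethyl-1,3,2-dioxaborolane; 14 2-bromopropene
Product: 18 [3,5-bis(methoxymethoxy)-4-[(2S)-5-methyl-2-(prop-1-en-2-yl)hex-4-en-1-yl]phenoxy]triisopropylsilane, via isopropenyllithium 15 (not isolated), via isopropenyl borate complex 16 (not isolated), via β-iodoalkyl boronate 17 (not isolated)
Conditions: 14, t-BuLi (2 equiv per 14), Et2O, −78 °C; then 13, THF, −78 °C; I2, MeOH, −78 °C; NaOMe, MeOH, −78 → 0 °C; Na2S2O3 work-up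
Reagents that add atoms: none
Why: Zweifel olefination, in which iodine activates the alkenyl group of the borate, the secondary alkyl group migrates from boron to carbon with retention at C2'' and methoxide-induced anti elimination of boron and iodide releases the 1,1-disubstituted alkene without acid or transition metal, the borate alkene being far more nucleophilic towards iodine at −78 °C than the isolated alkene or the arene.

Step 8
Reactants: 18 [3,5-bis(methoxymethoxy)-4-[(2S)-5-methyl-2-(prop-1-en-2-yl)hex-4-en-1-yl]phenoxy]triisopropylsilane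
Product: 19 [2-bromo-3,5-bis(methoxymethoxy)-4-[(2S)-5-methyl-2-(prop-1-en-2-yl)hex-4-en-1-yl]phenoxy]triisopropylsilane
Conditions: NBS (1.0 equiv), CH2Cl2, −78 → −30 °C, dark
Reagents that add atoms: N-bromosuccinimide, O=C1CCC(=O)N1Br
Why: electrophilic aromatic bromination of the trioxygenated ring should be much faster at low temperature than attack of NBS on the isolated alkenes, the two open ring positions are equivalent so one equivalent gives one monobromide, and bromine is chosen as the handle because deprotonation of a ring carbon next to the bulky, non-coordinating OTIPS group is not reliable.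

Step 9
Reactants: 20 methyl glycolate
Product: 21 methyl 2-[(triisopropylsilyl)oxy]acetate
Conditions: TIPSCl, imidazole, DMF, rt
Reagents that add atoms: triisopropylsilyl chloride, CC(C)[Si](Cl)(C(C)C)C(C)C
Why: routine O-silylation of an unhindered primary alcohol.

Step 10
Reactants: 21 methyl 2-[(triisopropylsilyl)oxy]acetate
Product: 22 N-methoxy-N-methyl-2-[(triisopropylsilyl)oxy]acetamide
Conditions: MeNH(OMe)·HCl, i-PrMgCl, THF, −20 → 0 °C
Reagents that add atoms: N,O-dimethylhydroxylamine hydrochloride, CNOC.Cl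
Why: aminolysis of the ester by the magnesium amide of N,O-dimethylhydroxylamine (Weinreb amide formation), which is fast at low temperature and does not touch the silyl ether.

Step 11
Reactants: 19 [2-bromo-3,5-bis(methoxymethoxy)-4-[(2S)-5-methyl-2-(prop-1-en-2-yl)hex-4-en-1-yl]phenoxy]triisopropylsilane; 22 N-methoxy-N-methyl-2-[(triisopropylsilyl)oxy]acetamide
Product: 24 1-[2,4-bis(methoxymethoxy)-3-[(2S)-5-methyl-2-(prop-1-en-2-yl)hex-4-en-1-yl]-6-[(triisopropylsilyl)oxy]phenyl]-2-[(triisopropylsilyl)oxy]ethan-1-one, via aryllithium 23 (not isolated)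
Conditions: t-BuLi (2.0 equiv), THF, −78 °C, 10 min; then 22, −78 → −30 °C; aq. NH4Cl
Reagents that add atoms: none
Why: bromine–lithium exchange outruns any other reaction of t-BuLi, the aryllithium is kept at −78 °C where a 1,3 O→C shift of the bulky TIPS group is slow, and its addition to the N-methoxy-N-methylamide stops at the chelated tetrahedral adduct that gives the ketone only on work-up (Weinreb ketone synthesis).

Step 12
Reactants: 24 1-[2,4-bis(methoxymethoxy)-3-[(2S)-5-methyl-2-(prop-1-en-2-yl)hex-4-en-1-yl]-6-[(triisopropylsilyl)oxy]phenyl]-2-[(triisopropylsilyl)oxy]ethan-1-one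
Product: 25 1-[2-hydroxy-4-(methoxymethoxy)-3-[(2S)-5-methyl-2-(prop-1-en-2-yl)hex-4-en-1-yl]-6-[(triisopropylsilyl)oxy]phenyl]-2-[(triisopropylsilyl)oxy]ethan-1-one
Conditions: MgBr2·OEt2 (3 equiv), n-BuSH (2 equiv), Et2O, 0 °C → rt, stopped at the monophenol
Reagents that add atoms: none
Why: magnesium chelated between the ketone oxygen and the ortho acetal oxygen activates only the MOM group next to the acyl group, whose methylene is taken up by the thiol, while the non-chelated para MOM ether and the poorly donating silyl ethers should remain (chelation-controlled Lewis acid cleavage of an acetal), and no protic acid is present that could add the freed phenol to the isopropenyl group.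

Step 13
Reactants: 25 1-[2-hydroxy-4-(methoxymethoxy)-3-[(2S)-5-methyl-2-(prop-1-en-2-yl)hex-4-en-1-yl]-6-[(triisopropylsilyl)oxy]phenyl]-2-[(triisopropylsilyl)oxy]ethan-1-one; 26 4-(methoxymethoxy)benzoic acid
Product: 27 5-(methoxymethoxy)-6-[(2S)-5-methyl-2-(prop-1-en-2-yl)hex-4-en-1-yl]-2-[2-[(triisopropylsilyl)oxy]acetyl]-3-[(triisopropylsilyl)oxy]phenyl 4-(methoxymethoxy)benzoate
Conditions: EDC·HCl, DMAP (1 equiv), CH2Cl2, rt
Reagents that add atoms: none
Why: Steglich esterification through the N-acylpyridinium ion acylates the single free phenol and avoids an acid chloride that would endanger the MOM ether of the acid; because the other ortho oxygen carries TIPS, the aroyl group can only sit on the oxygen next to the lavandulyl-bearing carbon.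

Step 14
Reactants: 27 5-(methoxymethoxy)-6-[(2S)-5-methyl-2-(prop-1-en-2-yl)hex-4-en-1-yl]-2-[2-[(triisopropylsilyl)oxy]acetyl]-3-[(triisopropylsilyl)oxy]phenyl 4-(methoxymethoxy)benzoate
Product: 28 1-[2-hydroxy-4-(methoxymethoxy)-3-[(2S)-5-methyl-2-(prop-1-en-2-yl)hex-4-en-1-yl]-6-[(triisopropylsilyl)oxy]phenyl]-3-[4-(methoxymethoxy)phenyl]-2-[(triisopropylsilyl)oxy]propane-1,3-dione (keto, enol and cyclic hemiketal forms; C2 of the dione unassigned)
Conditions: LiN(SiMe3)2 (3 equiv), THF, −78 → 0 °C; AcOH quench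
Reagents that add atoms: none
Why: Baker–Venkataraman rearrangement, in which the ketone enolate attacks the neighbouring aryl ester through a six-membered transition state and the acyl group moves from oxygen to carbon, driven by formation of the doubly stabilised diketone enolate and phenoxide, with the lithium base and low temperature chosen to keep both TIPS ethers in place.

Step 15
Reactants: 28 1-[2-hydroxy-4-(methoxymethoxy)-3-[(2S)-5-methyl-2-(prop-1-en-2-yl)hex-4-en-1-yl]-6-[(triisopropylsilyl)oxy]phenyl]-3-[4-(methoxymethoxy)phenyl]-2-[(triisopropylsilyl)oxy]propane-1,3-dione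
Product: 29 7-(methoxymethoxy)-2-[4-(methoxymethoxy)phenyl]-8-[(2S)-5-methyl-2-(prop-1-en-2-yl)hex-4-en-1-yl]-3,5-bis[(triisopropylsilyl)oxy]-4H-chromen-4-one
Conditions: camphor-10-sulfonic acid (10 mol %), toluene, 40 °C
Reagents that add atoms: none
Why: acid-catalysed cyclodehydration of the Baker–Venkataraman diketone (6-exo-trig hemiketalisation of the phenol onto the aroyl ketone, then loss of water to the chromone), in which only the oxygen next to C8 is free to close ring C because the other ortho oxygen is still silylated, so the 8-substituted rather than the 6-substituted flavone results, and the catalytic, water-poor medium spares the MOM ethers.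

Step 16
Reactants: 29 7-(methoxymethoxy)-2-[4-(methoxymethoxy)phenyl]-8-[(2S)-5-methyl-2-(prop-1-en-2-yl)hex-4-en-1-yl]-3,5-bis[(triisopropylsilyl)oxy]-4H-chromen-4-one
Product: 31 7-hydroxy-2-(4-hydroxyphenyl)-8-[(2S)-5-methyl-2-(prop-1-en-2-yl)hex-4-en-1-yl]-3,5-bis[(triisopropylsilyl)oxy]-4H-chromen-4-one, via bis(trimethylsilyl) ether 30 (not isolated)
Conditions: TMSOTf, 2,2'-bipyridyl, MeCN/CH2Cl2, 0 °C → rt; then H2O, rt
Reagents that add atoms: none
Why: the silyl triflate–bipyridyl pair converts aromatic MOM ethers into aryl trimethylsilyl ethers under buffered, non-protic conditions and water then hydrolyses these labile silyl ethers (silyl-transfer dealkoxymethylation), so the oxygen at C7 is never a free phenol in the presence of a strong acid that could cyclise it onto the isopropenyl group, and the TIPS ethers are not affected.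

Step 17
Reactants: 31 7-hydroxy-2-(4-hydroxyphenyl)-8-[(2S)-5-methyl-2-(prop-1-en-2-yl)hex-4-en-1-yl]-3,5-bis[(triisopropylsilyl)oxy]-4H-chromen-4-one
Product: 32 3,5,7-trihydroxy-2-(4-hydroxyphenyl)-8-[(2S)-5-methyl-2-(prop-1-en-2-yl)hex-4-en-1-yl]-4H-chromen-4-one (target)
Conditions: TBAF, AcOH (1:1), THF, 0 °C → rt, under argon
Reagents that add atoms: none
Why: fluoride-induced desilylation buffered with acetic acid removes the TIPS groups from the enolic 3-oxygen and the peri 5-oxygen, both good leaving groups, without acid or strong base that could alter the lavandulyl chain or its stereocentre.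

**Compound list**

1 | phloroglucinol | Oc1cc(O)cc(O)c1 | starting material
2 | 5-[(triisopropylsilyl)oxy]benzene-1,3-diol | CC(C)[Si](Oc1cc(O)cc(O)c1)(C(C)C)C(C)C | intermediate
3 | [3,5-bis(methoxymethoxy)phenoxy]triisopropylsilane | COCOc1cc(OCOC)cc(O[Si](C(C)C)(C(C)C)C(C)C)c1 | intermediate
4 | 2-(bromomethyl)-4,4,5,5-tetramethyl-1,3,2-dioxaborolane | CC1(C)OB(CBr)OC1(C)C | starting material
5 | [2,6-bis(methoxymethoxy)-4-[(triisopropylsilyl)oxy]phenyl]lithium | [Li]c1c(OCOC)cc(O[Si](C(C)C)(C(C)C)C(C)C)cc1OCOC | intermediate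
6 | lithium (bromomethyl)[2,6-bis(methoxymethoxy)-4-[(triisopropylsilyl)oxy]phenyl](pinacolato)borate | [Li+].CC1(C)O[B-](CBr)(c2c(OCOC)cc(O[Si](C(C)C)(C(C)C)C(C)C)cc2OCOC)OC1(C)C | intermediate
7 | 2-[[2,6-bis(methoxymethoxy)-4-[(triisopropylsilyl)oxy]phenyl]methyl]-4,4,5,5-tetramethyl-1,3,2-dioxaborolane | CC1(C)OB(Cc2c(OCOC)cc(O[Si](C(C)C)(C(C)C)C(C)C)cc2OCOC)OC1(C)C | intermediate
8 | isobutyraldehyde | CC(C)C=O | starting material
9 | 2-methylprop-1-en-1-yl trifluoromethanesulfonate | CC(C)=COS(=O)(=O)C(F)(F)F | intermediate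
10 | tetravinyltin | C=C[Sn](C=C)(C=C)C=C | starting material
11 | vinyllithium | [Li]C=C | intermediate
12 | lithium [2,6-bis(methoxymethoxy)-4-[(triisopropylsilyl)oxy]benzyl](vinyl)(pinacolato)borate | [Li+].C=C[B-]1(Cc2c(OCOC)cc(O[Si](C(C)C)(C(C)C)C(C)C)cc2OCOC)OC(C)(C)C(C)(C)O1 | intermediate
13 | 2-[(2S)-1-[2,6-bis(methoxymethoxy)-4-[(triisopropylsilyl)oxy]phenyl]-5-methylhex-4-en-2-yl]-4,4,5,5-tetramethyl-1,3,2-dioxaborolane | CC1(C)OB([C@@H](CC=C(C)C)Cc2c(OCOC)cc(O[Si](C(C)C)(C(C)C)C(C)C)cc2OCOC)OC1(C)C | intermediate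
14 | 2-bromopropene | C=C(C)Br | starting material
15 | isopropenyllithium | [Li]C(C)=C | intermediate
16 | lithium isopropenyl borate complex of 13 | [Li+].C=C(C)[B-]1([C@@H](CC=C(C)C)Cc2c(OCOC)cc(O[Si](C(C)C)(C(C)C)C(C)C)cc2OCOC)OC(C)(C)C(C)(C)O1 | intermediate
17 | β-iodoalkyl boronate (both configurations at the boron-bearing carbon; (S) at C2'') | CC1(C)OB(C(C)(CI)[C@@H](CC=C(C)C)Cc2c(OCOC)cc(O[Si](C(C)C)(C(C)C)C(C)C)cc2OCOC)OC1(C)C | intermediate
18 | [3,5-bis(methoxymethoxy)-4-[(2S)-5-methyl-2-(prop-1-en-2-yl)hex-4-en-1-yl]phenoxy]triisopropylsilane | C=C(C)[C@@H](CC=C(C)C)Cc1c(OCOC)cc(O[Si](C(C)C)(C(C)C)C(C)C)cc1OCOC | intermediate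
19 | [2-bromo-3,5-bis(methoxymethoxy)-4-[(2S)-5-methyl-2-(prop-1-en-2-yl)hex-4-en-1-yl]phenoxy]triisopropylsilane | C=C(C)[C@@H](CC=C(C)C)Cc1c(OCOC)cc(O[Si](C(C)C)(C(C)C)C(C)C)c(Br)c1OCOC | intermediate
20 | methyl glycolate | COC(=O)CO | starting material
21 | methyl 2-[(triisopropylsilyl)oxy]acetate | COC(=O)CO[Si](C(C)C)(C(C)C)C(C)C | intermediate
22 | N-methoxy-N-methyl-2-[(triisopropylsilyl)oxy]acetamide | CON(C)C(=O)CO[Si](C(C)C)(C(C)C)C(C)C | intermediate
23 | aryllithium from 19 (lithium in place of bromine) | C=C(C)[C@@H](CC=C(C)C)Cc1c(OCOC)cc(O[Si](C(C)C)(C(C)C)C(C)C)c([Li])c1OCOC | intermediate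
24 | 1-[2,4-bis(methoxymethoxy)-3-[(2S)-5-methyl-2-(prop-1-en-2-yl)hex-4-en-1-yl]-6-[(triisopropylsilyl)oxy]phenyl]-2-[(triisopropylsilyl)oxy]ethan-1-one | C=C(C)[C@@H](CC=C(C)C)Cc1c(OCOC)cc(O[Si](C(C)C)(C(C)C)C(C)C)c(C(=O)CO[Si](C(C)C)(C(C)C)C(C)C)c1OCOC | intermediate
25 | 1-[2-hydroxy-4-(methoxymethoxy)-3-[(2S)-5-methyl-2-(prop-1-en-2-yl)hex-4-en-1-yl]-6-[(triisopropylsilyl)oxy]phenyl]-2-[(triisopropylsilyl)oxy]ethan-1-one | C=C(C)[C@@H](CC=C(C)C)Cc1c(OCOC)cc(O[Si](C(C)C)(C(C)C)C(C)C)c(C(=O)CO[Si](C(C)C)(C(C)C)C(C)C)c1O | intermediate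
26 | 4-(methoxymethoxy)benzoic acid | COCOc1ccc(C(=O)O)cc1 | starting material
27 | 5-(methoxymethoxy)-6-[(2S)-5-methyl-2-(prop-1-en-2-yl)hex-4-en-1-yl]-2-[2-[(triisopropylsilyl)oxy]acetyl]-3-[(triisopropylsilyl)oxy]phenyl 4-(methoxymethoxy)benzoate | C=C(C)[C@@H](CC=C(C)C)Cc1c(OCOC)cc(O[Si](C(C)C)(C(C)C)C(C)C)c(C(=O)CO[Si](C(C)C)(C(C)C)C(C)C)c1OC(=O)c2ccc(OCOC)cc2 | intermediate
28 | 1-[2-hydroxy-4-(methoxymethoxy)-3-[(2S)-5-methyl-2-(prop-1-en-2-yl)hex-4-en-1-yl]-6-[(triisopropylsilyl)oxy]phenyl]-3-[4-(methoxymethoxy)phenyl]-2-[(triisopropylsilyl)oxy]propane-1,3-dione | C=C(C)[C@@H](CC=C(C)C)Cc1c(OCOC)cc(O[Si](C(C)C)(C(C)C)C(C)C)c(C(=O)C(O[Si](C(C)C)(C(C)C)C(C)C)C(=O)c2ccc(OCOC)cc2)c1O | intermediate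
29 | 7-(methoxymethoxy)-2-[4-(methoxymethoxy)phenyl]-8-[(2S)-5-methyl-2-(prop-1-en-2-yl)hex-4-en-1-yl]-3,5-bis[(triisopropylsilyl)oxy]-4H-chromen-4-one | C=C(C)[C@@H](CC=C(C)C)Cc1c(OCOC)cc(O[Si](C(C)C)(C(C)C)C(C)C)c2c(=O)c(O[Si](C(C)C)(C(C)C)C(C)C)c(-c3ccc(OCOC)cc3)oc12 | intermediate
30 | 8-[(2S)-5-methyl-2-(prop-1-en-2-yl)hex-4-en-1-yl]-3,5-bis[(triisopropylsilyl)oxy]-7-[(trimethylsilyl)oxy]-2-[4-[(trimethylsilyl)oxy]phenyl]-4H-chromen-4-one | C=C(C)[C@@H](CC=C(C)C)Cc1c(O[Si](C)(C)C)cc(O[Si](C(C)C)(C(C)C)C(C)C)c2c(=O)c(O[Si](C(C)C)(C(C)C)C(C)C)c(-c3ccc(O[Si](C)(C)C)cc3)oc12 | intermediate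
31 | 7-hydroxy-2-(4-hydroxyphenyl)-8-[(2S)-5-methyl-2-(prop-1-en-2-yl)hex-4-en-1-yl]-3,5-bis[(triisopropylsilyl)oxy]-4H-chromen-4-one | C=C(C)[C@@H](CC=C(C)C)Cc1c(O)cc(O[Si](C(C)C)(C(C)C)C(C)C)c2c(=O)c(O[Si](C(C)C)(C(C)C)C(C)C)c(-c3ccc(O)cc3)oc12 | intermediate
32 | 3,5,7-trihydroxy-2-(4-hydroxyphenyl)-8-[(2S)-5-methyl-2-(prop-1-en-2-yl)hex-4-en-1-yl]-4H-chromen-4-one | C=C(C)[C@@H](CC=C(C)C)Cc1c(O)cc(O)c2c(=O)c(O)c(-c3ccc(O)cc3)oc12 | target

**Step count**

Total: 17 steps (steps 4, 5, 9 and 10 make the side components). Longest linear sequence: 13 steps (1, 2, 3, 6, 7, 8, 11, 12, 13, 14, 15, 16, 17).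

**Steps most likely to fail**

Step 6. The 1,2-shift of the arylmethyl group, which carries two ortho substituents, may be slow. Direct Suzuki-type transfer of the vinyl group or β-hydride loss from the alkylpalladium intermediate could then compete, and enantiofacial control with this migrating group may fall short. The fallback sets out from 7 and returns at 13 by reagent-controlled lithiation–borylation, which needs no catalyst. Commercial 4-methylpent-3-en-1-ol is carbamoylated (i-Pr2NCOCl, Et3N, reflux) to 4-methylpent-3-en-1-yl N,N-diisopropylcarbamate F1. Treatment with s-BuLi/(+)-sparteine in Et2O at −78 °C removes the pro-R proton next to oxygen and gives the configurationally stable (R)-1-lithio carbamate F2. Boronate 7 is added and captured with retention as the lithium borate complex F3. MgBr2·OEt2 and warming then drive the 1,2-shift of the arylmethyl group with inversion and loss of the carbamate, which gives 13.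

Step 11. The aryllithium is crowded by the neighbouring OTIPS group and may add to the amide too slowly, so that proton transfer from the amide or a 1,3 O→C silyl shift takes over. The fallback sets out from 19 and returns at 24 by using a smaller, more electrophilic carbonyl partner and adjusting the oxidation level afterwards. Ester 21 is reduced (i-Bu2AlH, CH2Cl2, −78 °C) to 2-[(triisopropylsilyl)oxy]acetaldehyde F4. The aryllithium from 19 (t-BuLi, THF, −78 °C) is added to it to give 1-[2,4-bis(methoxymethoxy)-3-[(2S)-5-methyl-2-(prop-1-en-2-yl)hex-4-en-1-yl]-6-[(triisopropylsilyl)oxy]phenyl]-2-[(triisopropylsilyl)oxy]ethan-1-ol F5 (both configurations at the carbinol carbon). Dess–Martin periodinane (NaHCO3, CH2Cl2) then oxidises the benzylic carbinol to 24.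

Step 12. Discrimination between the chelated ortho acetal and the non-chelated para acetal may be incomplete, so that both aryl MOM groups are partly lost. The fallback sets out from 24 and returns at 25 by moving the differentiation from the cleavage to the alkylation. Excess MgBr2·OEt2/n-BuSH is used until both aryl acetals are gone, giving 1-[2,4-dihydroxy-3-[(2S)-5-methyl-2-(prop-1-en-2-yl)hex-4-en-1-yl]-6-[(triisopropylsilyl)oxy]phenyl]-2-[(triisopropylsilyl)oxy]ethan-1-one F6. MOMCl (1.05 equiv) with i-Pr2NEt in CH2Cl2 at 0 °C then alkylates only the para hydroxyl, because the ortho hydroxyl is held in a hydrogen bond to the ketone, and gives 25.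

Further compounds
F1 | step 6 | 4-methylpent-3-en-1-yl N,N-diisopropylcarbamate | CC(C)=CCCOC(=O)N(C(C)C)C(C)C
F2 | step 6 | (R)-1-lithio-4-methylpent-3-en-1-yl N,N-diisopropylcarbamate (sparteine complex) | CC(C)N(C(C)C)C(=O)O[C@@H](CC=C(C)C)[Li]
F3 | step 6 | lithium borate complex of 7 and F2 | [Li+].CC(C)N(C(C)C)C(=O)O[C@@H](CC=C(C)C)[B-]1(Cc2c(OCOC)cc(O[Si](C(C)C)(C(C)C)C(C)C)cc2OCOC)OC(C)(C)C(C)(C)O1
F4 | step 11 | 2-[(triisopropylsilyl)oxy]acetaldehyde | O=CCO[Si](C(C)C)(C(C)C)C(C)C
F5 | step 11 | 1-[2,4-bis(methoxymethoxy)-3-[(2S)-5-methyl-2-(prop-1-en-2-yl)hex-4-en-1-yl]-6-[(triisopropylsilyl)oxy]phenyl]-2-[(triisopropylsilyl)oxy]ethan-1-ol | C=C(C)[C@@H](CC=C(C)C)Cc1c(OCOC)cc(O[Si](C(C)C)(C(C)C)C(C)C)c(C(O)CO[Si](C(C)C)(C(C)C)C(C)C)c1OCOC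
F6 | step 12 | 1-[2,4-dihydroxy-3-[(2S)-5-methyl-2-(prop-1-en-2-yl)hex-4-en-1-yl]-6-[(triisopropylsilyl)oxy]phenyl]-2-[(triisopropylsilyl)oxy]ethan-1-one | C=C(C)[C@@H](CC=C(C)C)Cc1c(O)cc(O[Si](C(C)C)(C(C)C)C(C)C)c(C(=O)CO[Si](C(C)C)(C(C)C)C(C)C)c1O
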